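**Retrosynthetic overview**

- The target comes from a 6,7-epoxy ketone by acid isomerisation to the diosphenol; the epoxide comes from a cross-conjugated dienone whose side chain is attached by hydroboration/B-alkyl Suzuki coupling of a C5 vinyl group with an (E)-vinyl iodide.
- The vinyl dienone comes (Wittig, then DDQ) from the Diels–Alder adduct of a ring-A 2-ethoxydiene with tiglic aldehyde; this [4+2] step builds ring B and the C5 quaternary centre.
- The diene comes from an enol triflate by Stille coupling; its C1 centre (CH3 versus CH2OAc) is made by the key C–O bond formation, an enantiotopic-methyl-selective C(sp3)–H acetoxylation of a gem-dimethyl ketone.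
- Ring A is bought as 2,2-dimethylcyclohexane-1,3-dione; ring B is formed second.

Assumption: of the two catalyst-controlled steps, step 2 is written for the amino acid enantiomer that gives the configuration drawn, and the sense of induction in step 4 is taken as written; both catalysts are available as either enantiomer.
Assumption: the Diels–Alder adduct 7 is drawn as the endo isomer; its C4a epimer is equally usable because C4a and C6 are erased in step 6. Locants in the text follow the naphthalene numbering of the names.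

**Step 1**
Reactants: 1 2,2-dimethylcyclohexane-1,3-dione
Product: 2 6,6-dimethyl-5-oxocyclohex-1-en-1-yl trifluoromethanesulfonate
Conditions: KN(SiMe3)2 (1.05 equiv), THF, −78 °C; then PhN(SO2CF3)2, −78 → 0 °C
Reagents that add atoms: N-phenylbis(trifluoromethanesulfonimide), O=S(=O)(N(c1ccccc1)S(=O)(=O)C(F)(F)F)C(F)(F)F
Why: Enol triflate formation: each carbonyl can enolise only away from the quaternary carbon, so one equivalent of base and O-sulfonylation give the mono enol triflate, in which the two methyl groups are now enantiotopic.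

**Step 2**
Reactants: 2 6,6-dimethyl-5-oxocyclohex-1-en-1-yl trifluoromethanesulfonate
Product: 3 [(1R)-1-methyl-2-oxo-6-(trifluoromethanesulfonyloxy)cyclohex-5-en-1-yl]methyl acetate
Conditions: Pd(OAc)2 (10 mol %), 2-amino-3,3-dimethylbutanoic acid (tert-leucine, 40 mol %; the enantiomer that delivers (R)-3), PhI(OAc)2 (1.5 equiv), AcOH/(CF3)2CHOH 1:4, 70 °C
Reagents that add atoms: (diacetoxyiodo)benzene, CC(=O)OI(OC(C)=O)c1ccccc1
Why: Proposed new method: the ketone condenses reversibly with the amino acid to an imine whose N,O-chelate holds divalent palladium beside the gem-dimethyl group, concerted metalation–deprotonation of one enantiotopic methyl gives a five-membered palladacycle in which the tert-butyl group of the chelate decides which methyl is palladated (this sets C1), PhI(OAc)2 oxidises it to tetravalent palladium, and C–OAc reductive elimination plus imine hydrolysis release 3 and the amino acid; the closest known reactions are the oxime-directed Pd(OAc)2/PhI(OAc)2 acetoxylation of methyl groups and the transient-directing-group β-C–H arylation of ketones, neither of which has been shown as an enantioselective methyl desymmetrisation by acetoxylation.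

**Step 3**
Reactants: 3 [(1R)-1-methyl-2-oxo-6-(trifluoromethanesulfonyloxy)cyclohex-5-en-1-yl]methyl acetate; 4 tributyl(1-ethoxyethenyl)stannane
Product: 5 [(1S)-6-(1-ethoxyethenyl)-1-methyl-2-oxocyclohex-5-en-1-yl]methyl acetate
Conditions: Pd(PPh3)4 (5 mol %), LiCl (3 equiv), 1,4-dioxane, 90 °C; filtration through basic alumina
Reagents that add atoms: none
Why: Stille coupling of a vinyl triflate with an α-alkoxyvinylstannane (chloride assists transmetalation) gives the 2-ethoxydiene directly without touching the ketone, the acetate or the C1 centre (the descriptor changes only because priorities change).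

**Step 4**
Reactants: 5 [(1S)-6-(1-ethoxyethenyl)-1-methyl-2-oxocyclohex-5-en-1-yl]methyl acetate; 6 (2E)-2-methylbut-2-enal
Product: 7 [(1S,4aS,5R,6S)-8-ethoxy-5-formyl-1,5,6-trimethyl-2-oxo-1,2,3,4,4a,5,6,7-octahydronaphthalen-1-yl]methyl acetate
Conditions: (3aR)-1-(2-methylphenyl)-3,3-diphenyltetrahydro-1H,3H-pyrrolo[1,2-c][1,3,2]oxazaborole (20 mol %), HN(SO2CF3)2 (18 mol %), threefold excess of the enal, CH2Cl2, −78 → −40 °C
Reagents that add atoms: none
Why: Catalytic enantioselective Diels–Alder reaction: the 2-ethoxy group makes the terminal CH2 of the diene nucleophilic so it bonds to the β-carbon of the enal ("para" regiochemistry) and the ring CH bonds to the α-carbon, while the protonated oxazaborolidine binds the s-trans enal and shields one face, which sets the quaternary C5 (and C6 through the E geometry); ring B is formed here.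

**Step 5**
Reactants: 7 [(1S,4aS,5R,6S)-8-ethoxy-5-formyl-1,5,6-trimethyl-2-oxo-1,2,3,4,4a,5,6,7-octahydronaphthalen-1-yl]methyl acetate
Product: 8 [(1S,4aR,5R,6S)-5-ethenyl-8-ethoxy-1,5,6-trimethyl-2-oxo-1,2,3,4,4a,5,6,7-octahydronaphthalen-1-yl]methyl acetate
Conditions: Ph3PCH3Br (1.5 equiv), KN(SiMe3)2 (1.4 equiv), THF, 0 °C; then 7, −78 → 0 °C
Reagents that add atoms: methyltriphenylphosphonium bromide, C[P+](c1ccccc1)(c1ccccc1)c1ccccc1.[Br-]
Why: Wittig methylenation: the non-enolisable aldehyde reacts far faster than the hindered α-quaternary ketone or the acetate, and no stereocentre is touched.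

**Step 6**
Reactants: 8 [(1S,4aR,5R,6S)-5-ethenyl-8-ethoxy-1,5,6-trimethyl-2-oxo-1,2,3,4,4a,5,6,7-octahydronaphthalen-1-yl]methyl acetate
Product: 10 [(1S,5R)-5-ethenyl-1,5,6-trimethyl-2,8-dioxo-1,2,3,4,5,8-hexahydronaphthalen-1-yl]methyl acetate, via cross-conjugated dienol ether 9 (not isolated)
Conditions: 2,3-dichloro-5,6-dicyano-1,4-benzoquinone (DDQ, 2.5 equiv), 1,4-dioxane, 25 → 60 °C; then H2O
Reagents that add atoms: water, O
Why: DDQ dehydrogenation of an enol ether, as in the conversion of steroidal 3-alkoxy-3,5-dienes to trienones: hydride abstraction from the allylic C4a–H gives an oxocarbenium ion, loss of a C7 proton gives 9, a second hydride abstraction at C6 and hydrolysis give the dienone; the saturated ketone is inert and the C5 quaternary centre prevents aromatisation.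

**Step 7**
Reactants: 11 but-2-yn-1-ol
Product: 12 (but-2-yn-1-yloxy)triethylsilane
Conditions: Et3SiCl, imidazole, CH2Cl2, 0 °C
Reagents that add atoms: chlorotriethylsilane, CC[Si](Cl)(CC)CC
Why: Standard silyl ether formation; the triethylsilyl group is chosen because the acid in the last step removes it.

**Step 8**
Reactants: 12 (but-2-yn-1-yloxy)triethylsilane
Product: 14 triethyl{[(2E)-3-iodobut-2-en-1-yl]oxy}silane, via alkenylzirconocene 13 (not isolated)
Conditions: Cp2Zr(H)Cl (1.3 equiv), THF, 25 → 40 °C; then I2, 0 °C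
Reagents that add atoms: iodine, [I][I]
Why: Hydrozirconation–iodination: syn addition of Zr–H places zirconium on the less hindered methyl-bearing carbon after equilibration with the slight excess of hydride, and iodinolysis with retention gives the E vinyl iodide.

**Step 9**
Reactants: 10 [(1S,5R)-5-ethenyl-1,5,6-trimethyl-2,8-dioxo-1,2,3,4,5,8-hexahydronaphthalen-1-yl]methyl acetate; 14 triethyl{[(2E)-3-iodobut-2-en-1-yl]oxy}silane
Product: 16 [(1S,5R)-1,5,6-trimethyl-5-{(3E)-3-methyl-5-[(triethylsilyl)oxy]pent-3-en-1-yl}-2,8-dioxo-1,2,3,4,5,8-hexahydronaphthalen-1-yl]methyl acetate, via alkylborane 15 (not isolated)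
Conditions: 9-BBN dimer (0.6 equiv), THF, 0 → 25 °C; then 14, PdCl2(dppf) (dppf = 1,1'-bis(diphenylphosphino)ferrocene, 5 mol %), AsPh3 (10 mol %), Cs2CO3, DMF/H2O, 25 °C
Reagents that add atoms: none
Why: Anti-Markovnikov hydroboration of the terminal vinyl group is faster than reduction of the two hindered ketones, and the B-alkyl Suzuki–Miyaura coupling joins C(sp3) to the vinyl iodide with retention of the E geometry.

**Step 10**
Reactants: 16 [(1S,5R)-1,5,6-trimethyl-5-{(3E)-3-methyl-5-[(triethylsilyl)oxy]pent-3-en-1-yl}-2,8-dioxo-1,2,3,4,5,8-hexahydronaphthalen-1-yl]methyl acetate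
Product: 17 [(1S,5S)-6,7-epoxy-1,5,6-trimethyl-5-{(3E)-3-methyl-5-[(triethylsilyl)oxy]pent-3-en-1-yl}-2,8-dioxo-1,2,3,4,5,6,7,8-octahydronaphthalen-1-yl]methyl acetate (either epoxide face)
Conditions: t-BuOOH (5.5 M in decane), 1,8-diazabicyclo[5.4.0]undec-7-ene (DBU), CH2Cl2, 0 → 25 °C
Reagents that add atoms: tert-butyl hydroperoxide, CC(C)(C)OO
Why: Weitz–Scheffer nucleophilic epoxidation attacks only the trisubstituted enone bond C6=C7 (the ring-fusion olefin is tetrasubstituted between two quaternary carbons, the side-chain olefin is electron-rich), and the non-nucleophilic base leaves the acetate alone; the epoxide configuration is lost in the next step.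

**Step 11**
Reactants: 17 [(1S,5S)-6,7-epoxy-1,5,6-trimethyl-5-{(3E)-3-methyl-5-[(triethylsilyl)oxy]pent-3-en-1-yl}-2,8-dioxo-1,2,3,4,5,6,7,8-octahydronaphthalen-1-yl]methyl acetate
Product: 19 [(1S,5S)-7-hydroxy-5-[(3E)-5-hydroxy-3-methylpent-3-en-1-yl]-1,5,6-trimethyl-2,8-dioxo-1,2,3,4,5,8-hexahydronaphthalen-1-yl]methyl acetate (CNP0512382.1), via silyl-protected diosphenol 18 (not isolated)
Conditions: p-toluenesulfonic acid monohydrate (TsOH·H2O, 0.3 equiv), THF, 0 → 25 °C; then H2O, 25 °C
Reagents that add atoms: none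
Why: Acid-catalysed isomerisation of an α,β-epoxy ketone to a diosphenol (opening at the tertiary C6, loss of the C7 proton, as in the preparation of 4-hydroxy-4-en-3-one steroids from 4,5-epoxy-3-ketones), followed by hydrolysis of the primary silyl ether; both quaternary centres are untouched.

**Compound list**

1 | 2,2-dimethylcyclohexane-1,3-dione | CC1(C)C(=O)CCCC1=O | starting material
2 | 6,6-dimethyl-5-oxocyclohex-1-en-1-yl trifluoromethanesulfonate | CC1(C)C(=O)CCC=C1OS(=O)(=O)C(F)(F)F | intermediate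
3 | [(1R)-1-methyl-2-oxo-6-(trifluoromethanesulfonyloxy)cyclohex-5-en-1-yl]methyl acetate | CC(=O)OC[C@@]1(C)C(=O)CCC=C1OS(=O)(=O)C(F)(F)F | intermediate
4 | tributyl(1-ethoxyethenyl)stannane | CCCC[Sn](CCCC)(CCCC)C(=C)OCC | starting material
5 | [(1S)-6-(1-ethoxyethenyl)-1-methyl-2-oxocyclohex-5-en-1-yl]methyl acetate | CC(=O)OC[C@@]1(C)C(=O)CCC=C1C(=C)OCC | intermediate
6 | (2E)-2-methylbut-2-enal | C/C=C(\C)C=O | starting material
7 | [(1S,4aS,5R,6S)-8-ethoxy-5-formyl-1,5,6-trimethyl-2-oxo-1,2,3,4,4a,5,6,7-octahydronaphthalen-1-yl]methyl acetate | CC(=O)OC[C@@]1(C)C(=O)CC[C@H]2C1=C(OCC)C[C@H](C)[C@@]2(C)C=O | intermediate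
8 | [(1S,4aR,5R,6S)-5-ethenyl-8-ethoxy-1,5,6-trimethyl-2-oxo-1,2,3,4,4a,5,6,7-octahydronaphthalen-1-yl]methyl acetate | CC(=O)OC[C@@]1(C)C(=O)CC[C@H]2C1=C(OCC)C[C@H](C)[C@@]2(C)C=C | intermediate
9 | [(1S,5R,6S)-5-ethenyl-8-ethoxy-1,5,6-trimethyl-2-oxo-1,2,3,4,5,6-hexahydronaphthalen-1-yl]methyl acetate | CC(=O)OC[C@@]1(C)C(=O)CCC2=C1C(OCC)=C[C@H](C)[C@@]2(C)C=C | intermediate
10 | [(1S,5R)-5-ethenyl-1,5,6-trimethyl-2,8-dioxo-1,2,3,4,5,8-hexahydronaphthalen-1-yl]methyl acetate | CC(=O)OC[C@@]1(C)C(=O)CCC2=C1C(=O)C=C(C)[C@@]2(C)C=C | intermediate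
11 | but-2-yn-1-ol | CC#CCO | starting material
12 | (but-2-yn-1-yloxy)triethylsilane | CC#CCO[Si](CC)(CC)CC | intermediate
13 | chloridobis(cyclopentadienyl)[(2E)-4-(triethylsilyloxy)but-2-en-2-yl]zirconium | C/C(=C\CO[Si](CC)(CC)CC)[Zr](Cl)(C1C=CC=C1)C1C=CC=C1 | intermediate
14 | triethyl{[(2E)-3-iodobut-2-en-1-yl]oxy}silane | I/C(C)=C/CO[Si](CC)(CC)CC | intermediate
15 | [(1S,5R)-5-[2-(9-borabicyclo[3.3.1]nonan-9-yl)ethyl]-1,5,6-trimethyl-2,8-dioxo-1,2,3,4,5,8-hexahydronaphthalen-1-yl]methyl acetate | CC(=O)OC[C@@]1(C)C(=O)CCC2=C1C(=O)C=C(C)[C@@]2(C)CCB3C4CCCC3CCC4 | intermediate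
16 | [(1S,5R)-1,5,6-trimethyl-5-{(3E)-3-methyl-5-[(triethylsilyl)oxy]pent-3-en-1-yl}-2,8-dioxo-1,2,3,4,5,8-hexahydronaphthalen-1-yl]methyl acetate | CC(=O)OC[C@@]1(C)C(=O)CCC2=C1C(=O)C=C(C)[C@@]2(C)CC/C(C)=C/CO[Si](CC)(CC)CC | intermediate
17 | [(1S,5S)-6,7-epoxy-1,5,6-trimethyl-5-{(3E)-3-methyl-5-[(triethylsilyl)oxy]pent-3-en-1-yl}-2,8-dioxo-1,2,3,4,5,6,7,8-octahydronaphthalen-1-yl]methyl acetate (either epoxide face) | CC(=O)OC[C@@]1(C)C(=O)CCC2=C1C(=O)C3OC3(C)[C@@]2(C)CC/C(C)=C/CO[Si](CC)(CC)CC | intermediate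
18 | [(1S,5S)-7-hydroxy-1,5,6-trimethyl-5-{(3E)-3-methyl-5-[(triethylsilyl)oxy]pent-3-en-1-yl}-2,8-dioxo-1,2,3,4,5,8-hexahydronaphthalen-1-yl]methyl acetate | CC(=O)OC[C@@]1(C)C(=O)CCC2=C1C(=O)C(O)=C(C)[C@@]2(C)CC/C(C)=C/CO[Si](CC)(CC)CC | intermediate
19 | [(1S,5S)-7-hydroxy-5-[(3E)-5-hydroxy-3-methylpent-3-en-1-yl]-1,5,6-trimethyl-2,8-dioxo-1,2,3,4,5,8-hexahydronaphthalen-1-yl]methyl acetate (CNP0512382.1) | CC(=O)OC[C@@]1(C)C(=O)CCC2=C1C(=O)C(O)=C(C)[C@@]2(C)CC/C(C)=C/CO | target

**Step count and risks**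

Total steps: 11 (9 in the main line, 2 for the vinyl iodide). Longest linear sequence: 9 (steps 1–6 and 9–11).

The three steps most likely to fail:

Step 2 (the new C–H acetoxylation): imine formation at the hindered ketone may be slow, the ketone may be oxidised at its CH2 side, or the two methyl groups may be poorly distinguished. The fallback uses known chemistry, sets out from 2 and returns at 3. Ketone 2 is reduced with BH3·SMe2 and (S)-1-methyl-3,3-diphenyltetrahydro-1H,3H-pyrrolo[1,2-c][1,3,2]oxazaborole (10 mol %) to (5R)-5-hydroxy-6,6-dimethylcyclohex-1-en-1-yl trifluoromethanesulfonate F1. Dehydrogenative silylation with Et2SiH2 and [Ir(cod)OMe]2 (cod = cycloocta-1,5-diene) gives (5R)-5-[(diethylsilyl)oxy]-6,6-dimethylcyclohex-1-en-1-yl trifluoromethanesulfonate F2. Hydroxyl-directed γ-C–H silylation ([Ir(cod)OMe]2, 3,4,7,8-tetramethyl-1,10-phenanthroline, norbornene, THF, 100 °C) is taken to occur at the methyl group trans to oxygen, as in the triterpenoid precedents, and closes the trans-fused oxasilolane (3aS,7aR)-2,2-diethyl-3a-methyl-2,3,3a,6,7,7a-hexahydro-1,2-benzoxasilol-4-yl trifluoromethanesulfonate F3. Tamao–Fleming oxidation (H2O2, KHCO3, KF) gives (5R,6S)-5-hydroxy-6-(hydroxymethyl)-6-methylcyclohex-1-en-1-yl trifluoromethanesulfonate F4. Acetylation of the primary hydroxyl (Ac2O, 2,4,6-collidine, −20 °C) gives [(1S,2R)-2-hydroxy-1-methyl-6-(trifluoromethanesulfonyloxy)cyclohex-5-en-1-yl]methyl acetate F5, and Dess–Martin oxidation of the secondary alcohol returns 3. If the cis methyl were silylated instead, the enantiomeric reduction catalyst would be used.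

Step 4 (enantioselective Diels–Alder): the diene is hindered and acid-labile, the enal is trisubstituted, and the enantioselectivity on this substrate is unproven. The fallback sets out from 5 and returns at 7. Catalyst control is given up: the cycloaddition is promoted by the achiral Lewis acid Me2AlCl (CH2Cl2, −78 °C). Because C1 is already a single enantiomer, addition to the two enal faces gives diastereomers, which are separated by preparative HPLC into 7 and [(1S,4aR,5S,6R)-8-ethoxy-5-formyl-1,5,6-trimethyl-2-oxo-1,2,3,4,4a,5,6,7-octahydronaphthalen-1-yl]methyl acetate F6, which is discarded.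

Step 11 (epoxy ketone to diosphenol): the tertiary cation can divert to an acyl-shift ring contraction, and the acid can ionise the allylic alcohol. The fallback sets out from 16 and returns at 19, replacing the epoxide route by regiodefined enol chemistry. RhCl(PPh3)3-catalysed 1,4-hydrosilylation with Et3SiH (benzene, 60 °C) reduces only the trisubstituted enone bond and gives [(1S,5R)-1,5,6-trimethyl-5-{(3E)-3-methyl-5-[(triethylsilyl)oxy]pent-3-en-1-yl}-2-oxo-8-[(triethylsilyl)oxy]-1,2,3,4,5,6-hexahydronaphthalen-1-yl]methyl acetate F7. Rubottom oxidation with one equivalent of dimethyldioxirane (acetone/CH2Cl2, −78 °C) and an aqueous citric acid work-up that removes both silyl groups gives [(1S,5R)-7-hydroxy-5-[(3E)-5-hydroxy-3-methylpent-3-en-1-yl]-1,5,6-trimethyl-2,8-dioxo-1,2,3,4,5,6,7,8-octahydronaphthalen-1-yl]methyl acetate F8. Cu(OAc)2 (2.2 equiv, aqueous MeOH, 25–50 °C) oxidises the α-ketol selectively to the 1,2-dione, which enolises to 19; the allylic alcohol is not touched.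

**Further compounds**

F1 | step 2 | (5R)-5-hydroxy-6,6-dimethylcyclohex-1-en-1-yl trifluoromethanesulfonate | CC1(C)[C@H](O)CCC=C1OS(=O)(=O)C(F)(F)F
F2 | step 2 | (5R)-5-[(diethylsilyl)oxy]-6,6-dimethylcyclohex-1-en-1-yl trifluoromethanesulfonate | CC1(C)[C@H](O[SiH](CC)CC)CCC=C1OS(=O)(=O)C(F)(F)F
F3 | step 2 | (3aS,7aR)-2,2-diethyl-3a-methyl-2,3,3a,6,7,7a-hexahydro-1,2-benzoxasilol-4-yl trifluoromethanesulfonate | C[C@]12C[Si](CC)(CC)O[C@@H]1CCC=C2OS(=O)(=O)C(F)(F)F
F4 | step 2 | (5R,6S)-5-hydroxy-6-(hydroxymethyl)-6-methylcyclohex-1-en-1-yl trifluoromethanesulfonate | C[C@]1(CO)[C@H](O)CCC=C1OS(=O)(=O)C(F)(F)F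
F5 | step 2 | [(1S,2R)-2-hydroxy-1-methyl-6-(trifluoromethanesulfonyloxy)cyclohex-5-en-1-yl]methyl acetate | CC(=O)OC[C@@]1(C)[C@H](O)CCC=C1OS(=O)(=O)C(F)(F)F
F6 | step 4 | [(1S,4aR,5S,6R)-8-ethoxy-5-formyl-1,5,6-trimethyl-2-oxo-1,2,3,4,4a,5,6,7-octahydronaphthalen-1-yl]methyl acetate | CC(=O)OC[C@@]1(C)C(=O)CC[C@@H]2C1=C(OCC)C[C@@H](C)[C@]2(C)C=O
F7 | step 11 | [(1S,5R)-1,5,6-trimethyl-5-{(3E)-3-methyl-5-[(triethylsilyl)oxy]pent-3-en-1-yl}-2-oxo-8-[(triethylsilyl)oxy]-1,2,3,4,5,6-hexahydronaphthalen-1-yl]methyl acetate (C6 epimers) | CC(=O)OC[C@@]1(C)C(=O)CCC2=C1C(O[Si](CC)(CC)CC)=CC(C)[C@@]2(C)CC/C(C)=C/CO[Si](CC)(CC)CC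
F8 | step 11 | [(1S,5R)-7-hydroxy-5-[(3E)-5-hydroxy-3-methylpent-3-en-1-yl]-1,5,6-trimethyl-2,8-dioxo-1,2,3,4,5,6,7,8-octahydronaphthalen-1-yl]methyl acetate (C6/C7 diastereomers) | CC(=O)OC[C@@]1(C)C(=O)CCC2=C1C(=O)C(O)C(C)[C@@]2(C)CC/C(C)=C/CO
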